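**Plan**

- Retrosynthesis: the enyne C(sp)–C(sp2) bond is cut first, giving ethynyl oxolane 11 and bromo-iodo-triene 19. The oxolane is then cut at O1–C2 and C4–C5 together.
- Enabling feature: ring atoms O1–C5 are an aldehyde C=O, and ring atoms C2–C3–C4 are the three carbons of an α-chiral allylsilane. C3 and C4 carry only hydrogen in the target, so the silicon that ends on C3 can be taken off afterwards.
- Forward: allylic chloride 3 → (S)-allylsilane 4 → SnCl4-chelate-controlled (3+2) annulation with benzyloxyacetaldehyde (closes the only ring) → protiodesilylation → CH2OBn arm turned into the ethynyl group → Sonogashira coupling with 19.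
- Side chain from octa-1,7-diyne: one alkyne becomes the E vinyl iodide; the other is formylated, bromo-olefinated (E) and cis-reduced (Z).
- Stereochemistry: C2 from the silane stereocentre (copper-catalysed asymmetric allylic silylation), transferred with inversion in the annulation; C5 set trans to C2 by chelation control; alkene geometry from syn hydrometalation, Takai olefination and a stereoretentive coupling.

Key step: step 3

Remark: the given descriptors correspond to the 2,5-trans oxolane, (2R,5S) in the name used for 20. Anhydrous CrBr2 is taken as an available reagent (otherwise prepared beforehand from CrBr3 and LiAlH4).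

**Route**

Step 1
Reactants: 1 methyl hex-5-enoate; 2 (Z)-1,4-dichlorobut-2-ene
Product: 3 methyl (5E)-7-chlorohept-5-enoate
Conditions: second-generation Grubbs catalyst (3 mol%), 2 (3 equiv), CH2Cl2, 40 °C
Reagents that add atoms: none
Why: Olefin cross-metathesis of the terminal alkene with the symmetrical dichlorobutene in excess transfers a chloroallyl end and should give mainly the E allylic chloride; no stereocentre is formed.

Step 2
Reactants: 3 methyl (5E)-7-chlorohept-5-enoate
Product: 4 methyl (5S)-5-[dimethyl(phenyl)silyl]hept-6-enoate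
Conditions: PhMe2Si–Bpin (1.5 equiv), CuCl (5 mol%), enantiopure six-membered-ring N-heterocyclic carbene precursor (5.5 mol%, antipode chosen to give the S silane), NaOMe (1.6 equiv), CH2Cl2, 0 °C
Reagents that add atoms: 2-[dimethyl(phenyl)silyl]-4,4,5,5-tetramethyl-1,3,2-dioxaborolane, CC1(C)OB(OC1(C)C)[Si](C)(C)c1ccccc1
Why: Copper-catalysed enantioselective γ-selective (SN2'-type) allylic substitution of a linear allylic chloride by the silyl group released from the Si–B reagent by methoxide, in which the chiral carbene on copper sets the Si-bearing stereocentre and methoxide is matched to the methyl ester.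

Step 3
Reactants: 4 methyl (5S)-5-[dimethyl(phenyl)silyl]hept-6-enoate; 5 benzyloxyacetaldehyde
Product: 6 methyl 4-[(2R,3S,5S)-5-[(benzyloxy)methyl]-3-[dimethyl(phenyl)silyl]oxolan-2-yl]butanoate
Conditions: SnCl4 (1.05 equiv, premixed with 5), 4 Å molecular sieves, CH2Cl2, −78 to −20 °C
Reagents that add atoms: none
Why: SnCl4 holds 5 as a five-membered chelate (carbonyl O and ether O); the terminal alkene carbon of 4 adds to the carbonyl carbon anti to the C–Si bond (anti-SE2'), forming the C4–C5 bond and a β-silyl cation bridged as a siliranium ion, and the tin alkoxide oxygen then opens this ion at the former silyl-bearing carbon while silicon shifts to the neighbouring carbon, forming the O1–C2 bond. The closest known reaction type is the Lewis-acid-promoted (3+2) annulation of α-chiral allylsilanes with aldehydes, a Hosomi–Sakurai addition diverted from loss of silicon to 1,2-silyl migration and ring closure. The oxolane closes by backside opening of the three-membered siliranium ion, formally a 5-endo closure that is feasible because the carbon attacked is cationic. C2 is set by inversion at the stereocentre of (S)-4 (giving R), the transient C3 centre by the anti opening (silyl trans to the C2 chain), and C5 by the face of the chelated aldehyde that is attacked; bidentate chelates of α-alkoxy aldehydes are known in this reaction class to give the 2,5-trans ring, whereas monodentate activation gives the cis ring. The step needs annulation to win over simple allylation, which the poorly leaving SiMe2Ph group, low temperature and a non-nucleophilic counter-ion should secure, and it needs 2,5-trans selectivity, which the chelating benzyloxymethyl arm should secure; this is why the alkyne is made later from that arm.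

Step 4
Reactants: 6 methyl 4-[(2R,3S,5S)-5-[(benzyloxy)methyl]-3-[dimethyl(phenyl)silyl]oxolan-2-yl]butanoate
Product: 8 methyl 4-[(2R,5S)-5-[(benzyloxy)methyl]oxolan-2-yl]butanoate, via tetrabutylammonium carboxylate 7 (not isolated)
Conditions: TBAF (1 M in THF, wet, 5 equiv), DMF, 80 °C; then MeI (6 equiv), rt
Reagents that add atoms: iodomethane, CI
Why: Fluoride-promoted protiodesilylation of an unactivated C–SiMe2Ph bond (fluoride cleaves Si–phenyl first, then the fluorosilyl group leaves carbon with protonation by water), a known reaction of 3-silyl oxolanes from this annulation; the hydroxide formed should saponify the ester, so the carboxylate is re-methylated in the same flask by SN2 O-alkylation, and C2 and C5 are not touched.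

Step 5
Reactants: 8 methyl 4-[(2R,5S)-5-[(benzyloxy)methyl]oxolan-2-yl]butanoate
Product: 9 methyl 4-[(2R,5S)-5-(hydroxymethyl)oxolan-2-yl]butanoate
Conditions: H2 (1 atm), 10% Pd/C, EtOAc, rt
Reagents that add atoms: none
Why: Hydrogenolysis of the benzyl ether, at a stage where the molecule holds no alkene or alkyne and the stereocentres are not involved.

Step 6
Reactants: 9 methyl 4-[(2R,5S)-5-(hydroxymethyl)oxolan-2-yl]butanoate
Product: 10 methyl 4-[(2R,5S)-5-formyloxolan-2-yl]butanoate
Conditions: Dess–Martin periodinane (1.2 equiv), CH2Cl2, 0 °C to rt; used crude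
Reagents that add atoms: none
Why: Dess–Martin oxidation of the primary alcohol under mild conditions that should not epimerise the α-alkoxy aldehyde.

Step 7
Reactants: 10 methyl 4-[(2R,5S)-5-formyloxolan-2-yl]butanoate
Product: 11 methyl 4-[(2R,5S)-5-ethynyloxolan-2-yl]butanoate
Conditions: dimethyl (1-diazo-2-oxopropyl)phosphonate (1.3 equiv), K2CO3 (2 equiv), MeOH, 0 °C to rt
Reagents that add atoms: dimethyl (1-diazo-2-oxopropyl)phosphonate, COP(=O)(OC)C(=[N+]=[N-])C(C)=O
Why: Ohira–Bestmann variant of the Seyferth–Gilbert homologation (Horner–Wadsworth–Emmons-type addition–elimination, loss of N2, 1,2-hydrogen shift) turns the aldehyde into the terminal alkyne in K2CO3/MeOH, conditions matched to the methyl ester and mild enough to keep C5.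

Step 8
Reactants: 12 octa-1,7-diyne
Product: 14 (E)-1-iodooct-1-en-7-yne, via alkenylzirconocene chloride 13 (not isolated)
Conditions: Cp2Zr(H)Cl (1.0 equiv), 12 (3 equiv), THF, rt; then I2 (1.0 equiv), 0 °C
Reagents that add atoms: iodine, II
Why: Schwartz hydrozirconation adds Zr–H syn and anti-Markovnikov to one terminal alkyne (excess diyne holds it at mono-addition), and iodinolysis of the C–Zr bond with retention should give the E vinyl iodide.

Step 9
Reactants: 14 (E)-1-iodooct-1-en-7-yne
Product: 16 (E)-9-iodonon-8-en-2-ynal, via alkynylmagnesium bromide 15 (not isolated)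
Conditions: EtMgBr (1.05 equiv), THF, 0 °C to rt; DMF (3 equiv), 0 °C to rt; reverse quench into cold aqueous KH2PO4
Reagents that add atoms: N,N-dimethylformamide, CN(C)C=O
Why: Deprotonation of the terminal alkyne by the Grignard reagent (the vinyl iodide should not exchange with an alkyl Grignard reagent here) and formylation of the alkynyl Grignard with DMF, the buffered quench releasing the ynal.

Step 10
Reactants: 16 (E)-9-iodonon-8-en-2-ynal
Product: 17 (1E,9E)-1-bromo-10-iododeca-1,9-dien-3-yne
Conditions: CHBr3 (2 equiv), CrBr2 (6 equiv), THF, 0 °C to rt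
Reagents that add atoms: bromoform, BrC(Br)Br
Why: Takai olefination, in which the geminal dichromium species from CHBr3 and divalent chromium adds to the aldehyde and eliminates to the E bromoalkene; the bromide salt avoids halogen exchange and the vinyl iodide is inert to divalent chromium without nickel.

Step 11
Reactants: 17 (1E,9E)-1-bromo-10-iododeca-1,9-dien-3-yne
Product: 19 (1E,3Z,9E)-1-bromo-10-iododeca-1,3,9-triene, via dienylborane 18 (not isolated)
Conditions: dicyclohexylborane (1.1 equiv, from BH3·SMe2 and cyclohexene), THF, 0 °C; then AcOH, rt to 50 °C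
Reagents that add atoms: none
Why: Hydroboration–protonolysis, in which the hindered dialkylborane adds syn to the only alkyne (the two halo-alkenes are deactivated towards an electrophilic borane) and acetic acid cleaves the alkenyl C–B bond with retention, so the Z alkene should result whichever alkyne carbon carries boron.

Step 12
Reactants: 11 methyl 4-[(2R,5S)-5-ethynyloxolan-2-yl]butanoate; 19 (1E,3Z,9E)-1-bromo-10-iododeca-1,3,9-triene
Product: 20 methyl 4-[(2R,5S)-5-[(3E,9Z,11E)-12-bromododeca-3,9,11-trien-1-yn-1-yl]oxolan-2-yl]butanoate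
Conditions: Pd(PPh3)4 (5 mol%), CuI (10 mol%), i-Pr2NH (3 equiv), degassed THF, rt
Reagents that add atoms: none
Why: Sonogashira coupling, in which zerovalent palladium should insert into the vinyl C–I bond at room temperature much faster than into the dienyl C–Br bond and couple with retention of the E geometry, leaving the stereocentres untouched.

**Compound list**

1 | methyl hex-5-enoate | C=CCCCC(=O)OC | starting material
2 | (Z)-1,4-dichlorobut-2-ene | ClC/C=C\CCl | starting material
3 | methyl (5E)-7-chlorohept-5-enoate | COC(=O)CCC/C=C/CCl | intermediate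
4 | methyl (5S)-5-[dimethyl(phenyl)silyl]hept-6-enoate | C=C[C@@H]([Si](C)(C)c1ccccc1)CCCC(=O)OC | intermediate
5 | benzyloxyacetaldehyde | O=CCOCc1ccccc1 | starting material
6 | methyl 4-[(2R,3S,5S)-5-[(benzyloxy)methyl]-3-[dimethyl(phenyl)silyl]oxolan-2-yl]butanoate | COC(=O)CCC[C@@H]1[C@@H]([Si](C)(C)c2ccccc2)C[C@@H](COCc2ccccc2)O1 | intermediate
7 | tetrabutylammonium 4-[(2R,5S)-5-[(benzyloxy)methyl]oxolan-2-yl]butanoate | [O-]C(=O)CCC[C@@H]1CC[C@@H](COCc2ccccc2)O1.CCCC[N+](CCCC)(CCCC)CCCC | intermediate (not isolated)
8 | methyl 4-[(2R,5S)-5-[(benzyloxy)methyl]oxolan-2-yl]butanoate | COC(=O)CCC[C@@H]1CC[C@@H](COCc2ccccc2)O1 | intermediate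
9 | methyl 4-[(2R,5S)-5-(hydroxymethyl)oxolan-2-yl]butanoate | COC(=O)CCC[C@@H]1CC[C@@H](CO)O1 | intermediate
10 | methyl 4-[(2R,5S)-5-formyloxolan-2-yl]butanoate | COC(=O)CCC[C@@H]1CC[C@@H](C=O)O1 | intermediate
11 | methyl 4-[(2R,5S)-5-ethynyloxolan-2-yl]butanoate | COC(=O)CCC[C@@H]1CC[C@@H](C#C)O1 | intermediate
12 | octa-1,7-diyne | C#CCCCCC#C | starting material
13 | chloro[(E)-oct-1-en-7-yn-1-yl]bis(cyclopentadienyl)zirconium | Cl[Zr](/C=C/CCCCC#C)(C1C=CC=C1)C1C=CC=C1 | intermediate (not isolated)
14 | (E)-1-iodooct-1-en-7-yne | I/C=C/CCCCC#C | intermediate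
15 | bromo[(E)-8-iodooct-7-en-1-yn-1-yl]magnesium | Br[Mg]C#CCCCC/C=C/I | intermediate (not isolated)
16 | (E)-9-iodonon-8-en-2-ynal | O=CC#CCCCC/C=C/I | intermediate
17 | (1E,9E)-1-bromo-10-iododeca-1,9-dien-3-yne | Br/C=C/C#CCCCC/C=C/I | intermediate
18 | [(1E,3Z,9E)-1-bromo-10-iododeca-1,3,9-trien-4-yl]dicyclohexylborane (major regioisomer assumed) | Br/C=C/C=C(\CCCC/C=C/I)B(C1CCCCC1)C1CCCCC1 | intermediate (not isolated)
19 | (1E,3Z,9E)-1-bromo-10-iododeca-1,3,9-triene | Br/C=C/C=C\CCCC/C=C/I | intermediate
20 | methyl 4-[(2R,5S)-5-[(3E,9Z,11E)-12-bromododeca-3,9,11-trien-1-yn-1-yl]oxolan-2-yl]butanoate | COC(=O)CCC[C@@H]1CC[C@@H](C#C/C=C/CCCC/C=C\C=C\Br)O1 | target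

**Count**

Total steps: 12. Longest linear sequence: 8 (steps 1 to 7, then 12).

**Steps most likely to fail**

Step 3. What may go wrong: attack on the other aldehyde face if chelation is incomplete, giving the 2,5-cis ring, or loss of silicon from the β-silyl cation, giving the open-chain homoallylic alcohol. Fallback: stepwise ring construction by stereospecific iodoetherification, setting out from 5 and coming back at 8. Asymmetric allylboration of 5 with B-allyldiisopinocampheylborane (antipode chosen for the S alcohol) should give (S)-1-(benzyloxy)pent-4-en-2-ol F1. Cross-metathesis of F1 with 1 (second-generation Hoveyda–Grubbs catalyst) should give methyl (5E,8S)-9-(benzyloxy)-8-hydroxynon-5-enoate F2. I2 and NaHCO3 in dry MeCN should close F2 by anti 5-endo-trig iodoetherification, a process known to give 2,5-trans rings from E homoallylic alcohols, to methyl 4-[(2R,3S,5S)-5-[(benzyloxy)methyl]-3-iodooxolan-2-yl]butanoate F3. Bu3SnH with AIBN then removes iodine and gives 8.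

Step 4. What may go wrong: slow C–Si cleavage because no neighbouring hydroxyl assists, or ring opening by β-elimination of the ring oxygen from the carbanion-like intermediate. Fallback: oxidative removal of silicon, setting out from 6 and coming back at 8. Tamao–Fleming oxidation (Hg(OAc)2, AcOOH, AcOH) should replace silicon by hydroxyl with retention and give methyl 4-[(2R,3S,5S)-5-[(benzyloxy)methyl]-3-hydroxyoxolan-2-yl]butanoate F4. 1,1'-Thiocarbonyldiimidazole should give methyl 4-[(2R,3S,5S)-5-[(benzyloxy)methyl]-3-[(1H-imidazol-1-ylcarbonothioyl)oxy]oxolan-2-yl]butanoate F5. Barton–McCombie deoxygenation (Bu3SnH, AIBN, toluene, 90 °C) then gives 8.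

Step 11. What may go wrong: competing hydroboration of the halo-alkenes, incomplete protonolysis, or loss of halide. Fallback: the Z alkene is set before the bromide exists, setting out from 16 and coming back at 19. Luche reduction (NaBH4, CeCl3·7H2O, MeOH) should give (E)-9-iodonon-8-en-2-yn-1-ol F6. Activated zinc (Zn(Cu/Ag), MeOH/H2O), which reduces hydroxyl-activated alkynes cis-selectively and leaves isolated alkenes alone, should give (2Z,8E)-9-iodonona-2,8-dien-1-ol F7. MnO2 in CH2Cl2 should give (2Z,8E)-9-iodonona-2,8-dienal F8. Takai bromo-olefination of F8 (CHBr3, CrBr2, THF) then gives 19.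

**Further compounds**

F1 | step 3 | (S)-1-(benzyloxy)pent-4-en-2-ol | C=CC[C@H](O)COCc1ccccc1
F2 | step 3 | methyl (5E,8S)-9-(benzyloxy)-8-hydroxynon-5-enoate | COC(=O)CCC/C=C/C[C@H](O)COCc1ccccc1
F3 | step 3 | methyl 4-[(2R,3S,5S)-5-[(benzyloxy)methyl]-3-iodooxolan-2-yl]butanoate | COC(=O)CCC[C@@H]1[C@@H](I)C[C@@H](COCc2ccccc2)O1
F4 | step 4 | methyl 4-[(2R,3S,5S)-5-[(benzyloxy)methyl]-3-hydroxyoxolan-2-yl]butanoate | COC(=O)CCC[C@@H]1[C@@H](O)C[C@@H](COCc2ccccc2)O1
F5 | step 4 | methyl 4-[(2R,3S,5S)-5-[(benzyloxy)methyl]-3-[(1H-imidazol-1-ylcarbonothioyl)oxy]oxolan-2-yl]butanoate | COC(=O)CCC[C@@H]1[C@@H](OC(=S)n2ccnc2)C[C@@H](COCc2ccccc2)O1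
F6 | step 11 | (E)-9-iodonon-8-en-2-yn-1-ol | OCC#CCCCC/C=C/I
F7 | step 11 | (2Z,8E)-9-iodonona-2,8-dien-1-ol | OC/C=C\CCCC/C=C/I
F8 | step 11 | (2Z,8E)-9-iodonona-2,8-dienal | O=C/C=C\CCCC/C=C/I
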